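The numbers in the tables are simulated on assumed constants; the scatter is artificial.

J comes slowly in the earlier runs, so we reckon with the fraction of G that has not become J and define a loss constant κ, the apparent first-order constant: the logarithm of one over that fraction, divided by the time.

| setting | west | south | south-west | flask |
|---|---|---|---|---|
| G | 0.010 M | 0.040 M | 0.020 M | 0.020 M |
| D | 1 equiv | 1 equiv | 2 equiv | 1.00 equiv |
| remark | run made earlier | run made earlier | run made earlier |  |
| time |  |  |  | 50 min |

| run | time / min | J / % | E / % |
|---|---|---|---|
| west | 5.00 | 6 | 2 |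
| west | 8.00 | 5 | 0 |
| west | 12.0 | 7 | 2 |
| west | 20.0 | 11 | 0 |
| west | 40.0 | 16 | 0 |
| west | 60.0 | 25 | 0 |
| south | 10.0 | 7 | 1 |
| south | 20.0 | 15 | 7 |
| south | 30.0 | 19 | 11 |
| south | 40.0 | 26 | 17 |
| south | 50.0 | 31 | 22 |
| south | 60.0 | 30 | 24 |
| south-west | 12.0 | 12 | 1 |
| south-west | 25.0 | 21 | 6 |
| south-west | 40.0 | 24 | 14 |
| south-west | 50.0 | 31 | 12 |
| south-west | 60.0 | 35 | 24 |

(scatter of a reading: 2 percentage points)

- what is said of J includes E
- E is a solid; its amount is given per volume of the solution

- amount of J and E together at 50 min, in percent of the G charged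
- concentration of J in solution at 50 min, in percent of saturation

Two extreme versions of the flask can be solved in the head. If it ran like the west run, whose last reading gives κ = 0.00479 min⁻¹, it would hold 21.3% of its G as J and E together at 50 min. If it ran like the south run, whose reading at 50.0 min gives 0.00742 min⁻¹, it would hold 31.0%. The flask has cG = 0.020 M, twice the west charge and half the south one, so we take the geometric mean, 0.00597 min⁻¹, as the flask's loss constant κ, and this gives 25.8%. The last south reading puts dissolved J at about 2.40 mM, which is 12.0% of the flask's charge. Our total stands above that, so we expect cJ at saturation and the excess as E.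

The forecast gave 25% and 100%, reasoning that “the solution should sit at saturation by 50 min”.

The flask gives 25.8% and 100%.

    D + L → J (k = 27.0 M⁻¹ min⁻¹)
    E ⇌ J, rate k2*(cs2 - [J]) while solid is left; crystals form when [J] > cs2 (solubility = 2.50 mM, k = 10.0 min⁻¹)
    G + D ⇌ X (K = 110 M⁻¹, k = 16.0 M⁻¹ min⁻¹)
    G ⇌ L (K = 0.0570, k = 0.0800 min⁻¹)

The flask's result returns κ = 0.00597 min⁻¹. With the step from L back to G taken away, the flask reaches 80.4% of J and E at 50 min, and left ten times as long with that step in place it reaches 86.4%, so its slowness comes in part from that return of L together with the time of the reading. Stepping κ down from the west run by the factor that separates the west run from the flask gives 0.00385 min⁻¹ for the neighbour at 0.0050 M, hence 17.5%, and that neighbour gives 16.2%.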